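## Analysis of the target

The target 18 is a flavonol: a 4H-chromen-4-one in which ring A is fused to the pyranone ring C, with a 4-methoxyphenyl group (ring B) on C2 and the enolic hydroxyl on C3. Ring A has a phloroglucinol pattern: a free 5-OH chelated to the C4 carbonyl, a 7-OMe, and at C8, between O1 and the 7-methoxy group, a 1-(4-hydroxyphenyl)ethyl group whose phenol ring is called ring D here. The benzylic methine between ring A and ring D is the only stereocentre. With ring A > ring D > CH3 > H it is (R), and as nothing else is stereogenic it must be set by absolute control and then only preserved. Three things are sensitive. The methine is bonded to a very electron-rich arene, so strong acid can protonate ring A at that carbon and break the bond. The 3-hydroxypyranone is an oxidisable, chelating enol. Four phenolic oxygens must end as two free hydroxyls (C5, ring D) and two methyl ethers (C7, C4'). The synthesis is hard because C8 is flanked by oxygen on both sides, because electrophilic substitution on ring A does not tell C6 from C8, and because the two aryl groups on the stereocentre differ too little for a catalyst without a handle. The strategy rests on C3 and C4 of ring C. The flavonol is the enol of a 2-arylchroman-3,4-dione, so both carbons are at the carbonyl oxidation level, and the C3–C4 bond can be made by joining two aldehyde carbons: one on C4a of ring A, the other on the carbon next to C2, which carries ring B and is tied to ring A through O1.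

## Retrosynthetic reasoning

**18 to 17.** The O–CH3 bond at C5 and the O–benzyl bond on ring D are cut last. The 5-methyl ether can be distinguished from the 7- and 4'-methyl ethers only by chelation to the C4 carbonyl, which exists only once ring C is closed. The benzyl ether survives every earlier step and falls to the same Lewis acid, so one operation frees both hydroxyls.

**17 to 15 through 16.** No skeletal bond is cut. Flavonol 17 is the enol of dione 16, and 16 is the oxidised form of acyloin 15. Read this way, the C2=C3 double bond needs no step of its own, and the configurations at C2 and C3 of 15 are irrelevant.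

**15 to 14.** The C3–C4 bond is cut. It is the only bond of ring C whose two carbons can both be aldehyde carbons, so the C3 oxygen and the C4 carbonyl arrive together. Cutting at O1–C2 or C2–C3 instead leads to chalcone or flavanone intermediates that still need oxygen at C3. The forward reaction must invert the polarity of one formyl carbon under conditions mild enough for an enolisable α-aryloxy aldehyde. That is the task of a carbene catalyst.

**14 to 13 to 9 + 12.** The ether bond between O1 and the ring B-bearing carbon is cut. The aliphatic aldehyde cannot be free while a phenoxide is alkylated, so it is carried as a dimethyl acetal in 12 and 13 and released by aqueous acid. The ring A aldehyde must already be present in 9, because its introduction needs the free phenol.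

**12 to 11 to 10.** The C–Br and one C–OMe bond of 12 come from bromo-alkoxylation of enol ether 11, which comes from aldehyde 10 by one-carbon olefination. This places bromine on the benzylic carbon without any bromination that could touch the anisole ring.

**9 to 7 through 8.** The bond between C4a and the formyl carbon is cut. The phenol of 7 has one free ortho position. A formylation delivered through the magnesium phenoxide goes only there and not to the equally electron-rich carbon between the two methoxy groups.

**7 to 6.** The C–H bond of the stereocentre is cut. The ortho hydroxyl of 6 is the handle. It lets a chiral Brønsted acid turn the alkene into a hydrogen-bonded quinone methide and direct a hydride donor to one face. The centre is set on a small intermediate, before any enolisable or acid-labile function is present.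

**6 to 4 through 5, and 4 to 3 to 1 + 2.** The alkene carbon comes from a methyl Grignard addition to ketone 4 and loss of water from carbinol 5. Ketone 4 comes from oxidation of benzhydrol 3, and 3 from addition of aryl Grignard reagent 2 to aldehyde 1. The formyl carbon of 1 becomes the stereocentre carbon, so the position of the side chain on ring A (ortho to the hydroxyl, between hydroxyl and methoxy) is bought with 1. A Lewis-acid acylation of a phenol was set aside because it would endanger the benzyl ether and leave the ortho/para question open.

## Alternatives that were turned down

**Alternative 1:** Carbene C–H insertion that makes the methyl carbon from a methoxymethyl ether.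
- **Disconnection:** the bond from the stereocentre to its methyl carbon, that carbon being traced back to the O–CH2–O carbon of a methoxymethyl ether on the neighbouring ring A oxygen.
- **Forward key step:** a diaryl diazomethane is decomposed by a chiral dirhodium tetracarboxylate. The donor/donor carbene inserts into a C–H bond of the acetal methylene and gives the 2-methoxy-2,3-dihydrobenzofuran A1, with the benzylic centre set by the catalyst.
- **For it:** a C–C bond and the stereocentre are made in one catalytic operation, and the two aryl groups are told apart by the tether, not by their electronics. On this point it is at least as strong as the transfer hydrogenation used here.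
- **Against it:** in A1 the future methyl carbon is at the aldehyde oxidation level. Opening the cyclic acetal gives a lactol whose open form is an α,α-diaryl acetaldehyde. The hydrogen on the stereocentre is then doubly benzylic and α to a carbonyl, so the configuration can be lost by enolisation. Two more steps (reduction, deoxygenation of the primary alcohol) are needed only to reach the phenol obtained here as 7. The other ortho substituent of ring A is a methoxy group whose C–H bonds lie at the same distance from the carbene, so site selectivity is a second open question.
- **Comparison:** the chosen route reaches 7 in four steps and creates the centre in a step after which no acidic or ionisable position adjoins it. Alternative 1 spends its risk on the stereocentre and still has ring C ahead.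

**Alternative 2:** Benzannulation that builds ring A around the stereocentre.
- **Disconnection:** ring A itself, at C7–C8, C6–C7 and C4a–C8a, so that the arene is assembled around a side chain that already holds the stereocentre.
- **Forward key step:** heating an alkoxycyclobutenone with a silyl ynol ether that carries the 1-arylethyl group. Electrocyclic opening to a vinylketene, [2+2] addition to the alkyne, a second ring opening, six-electron closure and tautomerisation give phenol A2.
- **For it:** the substitution pattern of ring A is fixed by the cascade. The side chain lies between two oxygens by construction, and the three ring A oxygens are different from the start (free hydroxyl, ethyl ether, silyl ether). On oxygen differentiation it is stronger than the chosen route, where O5 and O7 are both methyl ethers until the last step.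
- **Against it:** ring A with this pattern can be bought (as 1), so three C–C bonds are made that need not be made. The stereocentre must be installed earlier on a small propargylic fragment and carried as a benzylic and propargylic C–H through strong base and prolonged heating, where propargyl–allenyl isomerisation would erase it. The ethyl ether sits at the future C5 and must be cleaved, the silyl ether must be exchanged for methyl, and ring C is still ahead.
- **Comparison:** several more steps for ring A alone and a less secure stereocentre. The chosen route gives up the built-in differentiation of the oxygens and replaces it by a chelation-controlled demethylation at the end.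

**Alternative 3:** Diketone dianion that closes ring A onto a thiomethyl pyranone.
- **Disconnection:** C8–C8a, with rings B and C complete and ring A grown from a side chain on the pyranone.
- **Forward key step:** the dianion of a 1,3-diketone chain on the future C4a attacks the neighbouring thiomethyl-bearing ring carbon through its terminal carbanion (the future C8, which carries the 1-arylethyl group). Loss of thiolate and tautomerisation give the 5,7-dihydroxyflavone A3 with its 3-oxygen as a benzyl ether.
- **For it:** ring A arrives with 5-OH and 7-OH free and chemically distinct, so the 7-OH can be methylated alone and both benzyl ethers then fall in one hydrogenolysis. This endgame keeps every Lewis acid away from the acid-sensitive aryl–methine bond and is milder than step 12 here.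
- **Against it:** the substrate is a fully substituted pyranone with an aryl group, a benzyloxy group, a thiomethyl leaving group and a dioxoalkyl chain ending in the stereocentre, and is a long synthesis in itself. A branched secondary carbanion must attack a tetrasubstituted sp2 carbon while the same dianion can add at C2 or close through oxygen. Tricarbonyl chains of this kind self-condense, and the chiral arylbutanoyl piece needs its own asymmetric synthesis.
- **Comparison:** more steps and a key step with several competing modes, against a route whose ring A is purchased. What alternative 3 offers in return is the gentler final deprotection, which the chosen route answers with low temperature, a cation scavenger and a hydrogenolysis-based fallback.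

Key step: step 10

## Route

Remark on the chemistry: the (R) centre requires hydride delivery in step 4 to the Si face of the methide carbon (ring A > ring D > CH3). (R)-TRIP is written; its antipode is the one to use should the sense of induction prove opposite.

Step 1
Reactants: 1 2-hydroxy-4,6-dimethoxybenzaldehyde; 2 4-(benzyloxy)phenylmagnesium bromide (commercial THF solution)
Product: 3 2-{[4-(benzyloxy)phenyl](hydroxy)methyl}-3,5-dimethoxyphenol (racemic)
Conditions: 2 (2.3 equiv), THF, 0 °C to rt; sat. aq. NH4Cl
Reagents that add atoms: none
Why: Grignard addition to a salicylaldehyde: the first equivalent of 2 removes the phenol proton and the magnesium phenoxide chelate accepts the second at the formyl carbon. The electron-rich benzhydrol ionises easily, so it should be kept neutral and carried on crude.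

Step 2
Reactants: 3 2-{[4-(benzyloxy)phenyl](hydroxy)methyl}-3,5-dimethoxyphenol
Product: 4 [4-(benzyloxy)phenyl](2-hydroxy-4,6-dimethoxyphenyl)methanone
Conditions: activated MnO2 (10 equiv), CH2Cl2, rt
Reagents that add atoms: none
Why: Oxidation of a doubly benzylic alcohol by MnO2 under neutral heterogeneous conditions, which should spare the free phenol and the benzyl ether. The product is stabilised by the hydrogen bond between the hydroxyl and the ketone.

Step 3
Reactants: 4 [4-(benzyloxy)phenyl](2-hydroxy-4,6-dimethoxyphenyl)methanone
Product: 6 2-{1-[4-(benzyloxy)phenyl]ethenyl}-3,5-dimethoxyphenol, via tertiary carbinol 5 (not isolated)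
Conditions: MeMgBr (3.5 equiv), THF, 0 °C to rt; sat. aq. NH4Cl; then PPTS (5 mol %), toluene, 40 °C
Reagents that add atoms: methylmagnesium bromide, C[Mg]Br
Why: Grignard addition of the smallest carbon nucleophile to a ketone that has no α-hydrogen and is activated by the magnesium phenoxide chelate, followed by E1 loss of water from 5 through a cation stabilised by both aryl groups. A weak acid and mild warming should limit cationic dimerisation of the electron-rich alkene.

Step 4
Reactants: 6 2-{1-[4-(benzyloxy)phenyl]ethenyl}-3,5-dimethoxyphenol
Product: 7 2-[(1R)-1-[4-(benzyloxy)phenyl]ethyl]-3,5-dimethoxyphenol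
Conditions: (R)-TRIP (5 mol %), Hantzsch ester (1.3 equiv), CH2Cl2, 0 °C to rt
Reagents that add atoms: none
Why: Chiral-phosphoric-acid-catalysed asymmetric transfer hydrogenation of an ortho-hydroxy 1,1-diarylethene: protonation at the methylene gives an ortho-quinone methide held by the phosphate through the phenol O–H, and the Hantzsch ester bound to the same phosphate delivers hydride to one face. Delivery to the Si face of the methide carbon sets the (R) centre. The product has no alkene and cannot re-ionise, so the centre stays fixed.

Step 5
Reactants: 7 2-[(1R)-1-[4-(benzyloxy)phenyl]ethyl]-3,5-dimethoxyphenol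
Product: 9 3-[(1R)-1-[4-(benzyloxy)phenyl]ethyl]-2-hydroxy-4,6-dimethoxybenzaldehyde, via hydroxymethylphenol 8 (not isolated)
Conditions: MgCl2 (2 equiv), Et3N (4 equiv), (CH2O)n (6 equiv), MeCN, reflux; then dilute aq. HCl
Reagents that add atoms: paraformaldehyde (as formaldehyde), C=O
Why: Magnesium-mediated ortho-formylation (Casnati–Skattebøl): formaldehyde bound to the magnesium phenoxide is delivered to the only free ortho carbon, and 8 is oxidised in the flask by hydride transfer to a second formaldehyde. Coordination steers the electrophile away from the equally electron-rich carbon between the two methoxy groups. The weakly basic medium leaves the benzylic centre and the benzyl ether untouched.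

Step 6
Reactants: 10 4-methoxybenzaldehyde
Product: 11 1-methoxy-4-(2-methoxyethenyl)benzene (E/Z mixture)
Conditions: Ph3P(CH2OMe)Cl (1.3 equiv), KOtBu (1.3 equiv), THF, 0 °C to rt
Reagents that add atoms: (methoxymethyl)triphenylphosphonium chloride, COC[P+](c1ccccc1)(c1ccccc1)c1ccccc1.[Cl-]
Why: Wittig methoxymethylenation of an aromatic aldehyde. Both alkene isomers serve equally in the next step.

Step 7
Reactants: 11 1-methoxy-4-(2-methoxyethenyl)benzene
Product: 12 1-(1-bromo-2,2-dimethoxyethyl)-4-methoxybenzene (racemic)
Conditions: NBS (1.05 equiv), MeOH, −20 to 0 °C
Reagents that add atoms: N-bromosuccinimide, O=C1CCC(=O)N1Br; methanol, CO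
Why: Bromo-methoxylation of an enol ether: bromine adds to the nucleophilic benzylic carbon and methanol captures the oxocarbenium ion, giving the α-bromo dimethyl acetal regiospecifically. At low temperature the enol ether should react far faster than the anisole ring.

Step 8
Reactants: 9 3-[(1R)-1-[4-(benzyloxy)phenyl]ethyl]-2-hydroxy-4,6-dimethoxybenzaldehyde; 12 1-(1-bromo-2,2-dimethoxyethyl)-4-methoxybenzene
Product: 13 3-[(1R)-1-[4-(benzyloxy)phenyl]ethyl]-2-[2,2-dimethoxy-1-(4-methoxyphenyl)ethoxy]-4,6-dimethoxybenzaldehyde (both epimers at the ether carbon)
Conditions: Cs2CO3 (1.5 equiv), DMF, 50 °C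
Reagents that add atoms: none
Why: Williamson ether synthesis with an activated 4-methoxybenzylic bromide and a caesium phenoxide in DMF. The carbon next to the bromide carries no acidic hydrogen, so E2 loss of HBr is not available. The new ether carbon forms as both epimers, which does not matter because it becomes sp2 in 17.

Step 9
Reactants: 13 3-[(1R)-1-[4-(benzyloxy)phenyl]ethyl]-2-[2,2-dimethoxy-1-(4-methoxyphenyl)ethoxy]-4,6-dimethoxybenzaldehyde
Product: 14 3-[(1R)-1-[4-(benzyloxy)phenyl]ethyl]-4,6-dimethoxy-2-[1-(4-methoxyphenyl)-2-oxoethoxy]benzaldehyde (either epimer at the α-aryloxy carbon)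
Conditions: 2 M aq. HCl–THF (1:3), 40 °C
Reagents that add atoms: water, O
Why: Acid hydrolysis of a dimethyl acetal. Both ortho positions of the aryl ether are substituted, so the oxocarbenium ion cannot close a benzofuran, and the formyl group deactivates ring A against protonation at the carbon bearing the diarylmethine. The enolisable dialdehyde should be used at once without chromatography.

Step 10
Reactants: 14 3-[(1R)-1-[4-(benzyloxy)phenyl]ethyl]-4,6-dimethoxy-2-[1-(4-methoxyphenyl)-2-oxoethoxy]benzaldehyde
Product: 15 8-[(1R)-1-[4-(benzyloxy)phenyl]ethyl]-3-hydroxy-5,7-dimethoxy-2-(4-methoxyphenyl)-2,3-dihydro-4H-chromen-4-one (mixture of C2/C3 stereoisomers)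
Conditions: 2-(pentafluorophenyl)-6,7-dihydro-5H-pyrrolo[2,1-c][1,2,4]triazol-2-ium tetrafluoroborate (15 mol %), i-Pr2NEt (15 mol %), degassed THF (0.02 M), rt, Ar
Reagents that add atoms: none
Why: The triazolylidene freed by the amine adds to a formyl carbon, proton transfer gives the Breslow intermediate (an enaminol acting as acyl anion), this carbon attacks the other formyl group across the ether tether, and collapse of the adduct returns the carbene and leaves the α-hydroxy ketone. The closest known reaction type is the carbene-catalysed intramolecular crossed benzoin cyclisation of 2-(2-oxoalkoxy)benzaldehydes to 3-hydroxychroman-4-ones, here with an aldehyde as the acceptor. Ring C closes by 6-exo-trig attack, forming C3–C4. The new centre at C3 and the labile one at C2 are left uncontrolled because both become sp2 in step 11, so an achiral catalyst suffices, and the (R) centre is remote and not acidic. Should the acyl anion form on the aliphatic aldehyde instead, hydroxyl and carbonyl are merely interchanged and the same enediol and dione 16 are reached in step 11. The step needs carbene catalysis to win over enolate chemistry: the competing aldol closes a five-membered ring to an adduct with a quaternary α-carbon that cannot dehydrate and reverts, whereas the aryl ketone conjugated with the dimethoxy ring A is the thermodynamic sink, and a catalytic weak amine keeps the enolate concentration low. The ortho ether tether places the two formyl carbons in a 1,6-relationship, which together with high dilution should favour ring closure over intermolecular benzoin and over loss of the aryloxy group from the Breslow intermediate. Air is excluded so that the Breslow intermediate is not oxidised to an acyl azolium.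

Step 11
Reactants: 15 8-[(1R)-1-[4-(benzyloxy)phenyl]ethyl]-3-hydroxy-5,7-dimethoxy-2-(4-methoxyphenyl)-2,3-dihydro-4H-chromen-4-one
Product: 17 8-[(1R)-1-[4-(benzyloxy)phenyl]ethyl]-3-hydroxy-5,7-dimethoxy-2-(4-methoxyphenyl)-4H-chromen-4-one, via chroman-3,4-dione 16 (not isolated)
Conditions: I2 (1.2 equiv), KOAc (3 equiv), AcOH, 80 °C
Reagents that add atoms: none
Why: Iodine oxidation of an acyloin through its enediol, the classical dehydrogenation of dihydroflavonols. Dione 16 enolises toward C2 because this gives the aromatic pyranone, which removes the centres at C2 and C3. Acetate buffers the HI formed, so the benzyl ether and the diarylmethine should be safe.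

Step 12
Reactants: 17 8-[(1R)-1-[4-(benzyloxy)phenyl]ethyl]-3-hydroxy-5,7-dimethoxy-2-(4-methoxyphenyl)-4H-chromen-4-one
Product: 18 3,5-dihydroxy-8-[(1R)-1-(4-hydroxyphenyl)ethyl]-7-methoxy-2-(4-methoxyphenyl)-4H-chromen-4-one
Conditions: BCl3 (6 equiv), pentamethylbenzene (3 equiv), CH2Cl2, −78 to 0 °C; MeOH, then aq. NaHCO3
Reagents that add atoms: none
Why: Lewis-acid ether cleavage: boron chelated between the C4 carbonyl and the 5-methoxy oxygen activates that methyl group alone for attack by chloride, while the 7- and 4'-methyl ethers, which cannot chelate, should stay. The benzyl ether is cleaved at low temperature, and pentamethylbenzene traps the benzyl cation before it can alkylate C6.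

## Compound list

1 | 2-hydroxy-4,6-dimethoxybenzaldehyde | O=Cc1c(O)cc(OC)cc1OC | starting material
2 | 4-(benzyloxy)phenylmagnesium bromide | Br[Mg]c1ccc(OCc2ccccc2)cc1 | starting material
3 | 2-{[4-(benzyloxy)phenyl](hydroxy)methyl}-3,5-dimethoxyphenol (racemic) | OC(c1ccc(OCc2ccccc2)cc1)c1c(O)cc(OC)cc1OC | intermediate
4 | [4-(benzyloxy)phenyl](2-hydroxy-4,6-dimethoxyphenyl)methanone | O=C(c1ccc(OCc2ccccc2)cc1)c1c(O)cc(OC)cc1OC | intermediate
5 | 2-{1-[4-(benzyloxy)phenyl]-1-hydroxyethyl}-3,5-dimethoxyphenol (racemic, not isolated) | CC(O)(c1ccc(OCc2ccccc2)cc1)c1c(O)cc(OC)cc1OC | intermediate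
6 | 2-{1-[4-(benzyloxy)phenyl]ethenyl}-3,5-dimethoxyphenol | C=C(c1ccc(OCc2ccccc2)cc1)c1c(O)cc(OC)cc1OC | intermediate
7 | 2-[(1R)-1-[4-(benzyloxy)phenyl]ethyl]-3,5-dimethoxyphenol | COc1cc(O)c([C@H](C)c2ccc(OCc3ccccc3)cc2)c(OC)c1 | intermediate
8 | 2-[(1R)-1-[4-(benzyloxy)phenyl]ethyl]-6-(hydroxymethyl)-3,5-dimethoxyphenol (not isolated) | COc1cc(OC)c([C@H](C)c2ccc(OCc3ccccc3)cc2)c(O)c1CO | intermediate
9 | 3-[(1R)-1-[4-(benzyloxy)phenyl]ethyl]-2-hydroxy-4,6-dimethoxybenzaldehyde | COc1cc(OC)c([C@H](C)c2ccc(OCc3ccccc3)cc2)c(O)c1C=O | intermediate
10 | 4-methoxybenzaldehyde | COc1ccc(C=O)cc1 | starting material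
11 | 1-methoxy-4-(2-methoxyethenyl)benzene (E/Z mixture) | COC=Cc1ccc(OC)cc1 | intermediate
12 | 1-(1-bromo-2,2-dimethoxyethyl)-4-methoxybenzene (racemic) | COc1ccc(C(Br)C(OC)OC)cc1 | intermediate
13 | 3-[(1R)-1-[4-(benzyloxy)phenyl]ethyl]-2-[2,2-dimethoxy-1-(4-methoxyphenyl)ethoxy]-4,6-dimethoxybenzaldehyde (both epimers at the ether carbon) | COc1ccc(C(Oc2c([C@H](C)c3ccc(OCc4ccccc4)cc3)c(OC)cc(OC)c2C=O)C(OC)OC)cc1 | intermediate
14 | 3-[(1R)-1-[4-(benzyloxy)phenyl]ethyl]-4,6-dimethoxy-2-[1-(4-methoxyphenyl)-2-oxoethoxy]benzaldehyde (either epimer at the α-aryloxy carbon) | COc1ccc(C(C=O)Oc2c([C@H](C)c3ccc(OCc4ccccc4)cc3)c(OC)cc(OC)c2C=O)cc1 | intermediate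
15 | 8-[(1R)-1-[4-(benzyloxy)phenyl]ethyl]-3-hydroxy-5,7-dimethoxy-2-(4-methoxyphenyl)-2,3-dihydro-4H-chromen-4-one (C2/C3 stereoisomer mixture) | COc1ccc(C2Oc3c([C@H](C)c4ccc(OCc5ccccc5)cc4)c(OC)cc(OC)c3C(=O)C2O)cc1 | intermediate
16 | 8-[(1R)-1-[4-(benzyloxy)phenyl]ethyl]-5,7-dimethoxy-2-(4-methoxyphenyl)-2H-chromene-3,4-dione (not isolated) | COc1ccc(C2Oc3c([C@H](C)c4ccc(OCc5ccccc5)cc4)c(OC)cc(OC)c3C(=O)C2=O)cc1 | intermediate
17 | 8-[(1R)-1-[4-(benzyloxy)phenyl]ethyl]-3-hydroxy-5,7-dimethoxy-2-(4-methoxyphenyl)-4H-chromen-4-one | COc1ccc(-c2oc3c([C@H](C)c4ccc(OCc5ccccc5)cc4)c(OC)cc(OC)c3c(=O)c2O)cc1 | intermediate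
18 | 3,5-dihydroxy-8-[(1R)-1-(4-hydroxyphenyl)ethyl]-7-methoxy-2-(4-methoxyphenyl)-4H-chromen-4-one | COc1ccc(-c2oc3c([C@H](C)c4ccc(O)cc4)c(OC)cc(O)c3c(=O)c2O)cc1 | target

## Step count and least certain steps

Total step count: 12. Longest linear sequence: 10 steps (steps 1–5 and 8–12). Steps 6 and 7 are the two-step side branch to 12.

**Step 10 (key step).** Three processes can take the material away.
- Loss of the aryloxy group: if the Breslow intermediate forms on the aliphatic aldehyde, β-elimination of the ring A phenoxide (a fair leaving group, being that of a salicylaldehyde) followed by acyl transfer would cleave the O1–C2 bond.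
- Slow carbene addition to the ring A aldehyde, which has two ortho substituents and is electron-rich.
- Base-mediated enolisation of the α-aryloxy aldehyde with reversible five-ring aldol trapping or self-condensation.

The fallback forms the same bond reductively and sets out from 14. SmI2 (2.5 equiv) in THF with t-BuOH at −78 °C should reduce the ring A aldehyde first. Its ketyl has no leaving group next to it and adds to the aliphatic aldehyde in a pinacol cyclisation. This gives 8-[(1R)-1-[4-(benzyloxy)phenyl]ethyl]-5,7-dimethoxy-2-(4-methoxyphenyl)-3,4-dihydro-2H-chromene-3,4-diol F1. IBX (2.5 equiv) in DMSO at rt then oxidises both carbinols without glycol cleavage to dione 16, which enolises, and the route is rejoined at 17.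

**Step 8.** Substitution may be slow, because the phenoxide of 9 is flanked by two substituents and the bromide is secondary and next to an acetal carbon. Ionisation of the bromide, followed by solvolysis or a hydride shift from the acetal carbon, may then compete. The fallback sets out from 9 and uses a far more reactive electrophile.
- Methyl 2-bromo-2-(4-methoxyphenyl)acetate F2 with K2CO3 in acetone at reflux should give methyl 2-{2-[(1R)-1-[4-(benzyloxy)phenyl]ethyl]-6-formyl-3,5-dimethoxyphenoxy}-2-(4-methoxyphenyl)acetate F3.
- LiAlH4 in THF at 0 °C reduces ester and aldehyde to 2-{2-[(1R)-1-[4-(benzyloxy)phenyl]ethyl]-6-(hydroxymethyl)-3,5-dimethoxyphenoxy}-2-(4-methoxyphenyl)ethan-1-ol F4.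
- Dess–Martin periodinane with NaHCO3 in CH2Cl2 oxidises both alcohols and rejoins the route at 14.

This also avoids the acidic unmasking of step 9.

**Step 4.** Facial selectivity may be poor, because the methoxy group on the second ortho position twists the quinone methide out of the geometry for which the acid is known to work. The long-lived cation may also be captured by ring A of a second molecule. The fallback keeps 6 but changes the mode of reduction to a hydrogenation directed by the phenol: [Rh(cod)2]BF4 with a Josiphos-type ferrocenyl diphosphine, H2 (10 bar), Et3N, MeOH. The phenoxide binds rhodium and the alkene is reduced within the chelate, not through a cation. It sets out from 6, comes back at 7, and makes no new compound (F0).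

**Step 12.** Several things can go wrong in the one-pot deprotection: over-cleavage of the 7- or 4'-methyl ether, C-benzylation of C6 if the cation is not trapped, Lewis-acid cleavage of the ring A–methine bond, or incomplete release of the product from its boron chelates. The fallback separates the two deprotections and sets out from 17.
- H2 (1 atm), Pd/C in EtOAc–MeOH removes the benzyl group without a cation and without touching the chromone double bond, giving 3-hydroxy-8-[(1R)-1-(4-hydroxyphenyl)ethyl]-5,7-dimethoxy-2-(4-methoxyphenyl)-4H-chromen-4-one F5.
- AlCl3 in MeCN at 50 °C then removes only the chelated 5-methyl group and arrives at 18.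

## Further compounds

F1 | step 10 | 8-[(1R)-1-[4-(benzyloxy)phenyl]ethyl]-5,7-dimethoxy-2-(4-methoxyphenyl)-3,4-dihydro-2H-chromene-3,4-diol (stereoisomer mixture at C2, C3, C4) | COc1ccc(C2Oc3c([C@H](C)c4ccc(OCc5ccccc5)cc4)c(OC)cc(OC)c3C(O)C2O)cc1
F2 | step 8 | methyl 2-bromo-2-(4-methoxyphenyl)acetate (racemic) | COC(=O)C(Br)c1ccc(OC)cc1
F3 | step 8 | methyl 2-{2-[(1R)-1-[4-(benzyloxy)phenyl]ethyl]-6-formyl-3,5-dimethoxyphenoxy}-2-(4-methoxyphenyl)acetate (both epimers) | COC(=O)C(Oc1c([C@H](C)c2ccc(OCc3ccccc3)cc2)c(OC)cc(OC)c1C=O)c1ccc(OC)cc1
F4 | step 8 | 2-{2-[(1R)-1-[4-(benzyloxy)phenyl]ethyl]-6-(hydroxymethyl)-3,5-dimethoxyphenoxy}-2-(4-methoxyphenyl)ethan-1-ol (both epimers) | OCC(Oc1c([C@H](C)c2ccc(OCc3ccccc3)cc2)c(OC)cc(OC)c1CO)c1ccc(OC)cc1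
F0 | step 4 | none | none
F5 | step 12 | 3-hydroxy-8-[(1R)-1-(4-hydroxyphenyl)ethyl]-5,7-dimethoxy-2-(4-methoxyphenyl)-4H-chromen-4-one | COc1ccc(-c2oc3c([C@H](C)c4ccc(O)cc4)c(OC)cc(OC)c3c(=O)c2O)cc1
A1 | alternative 1 | (3R)-3-[4-(benzyloxy)phenyl]-2,4,6-trimethoxy-2,3-dihydro-1-benzofuran (either C2 epimer) | COC1Oc2cc(OC)cc(OC)c2[C@H]1c1ccc(OCc2ccccc2)cc1
A2 | alternative 2 | 2-[(1R)-1-[4-(benzyloxy)phenyl]ethyl]-5-ethoxy-3-[(triisopropylsilyl)oxy]phenol | Oc1cc(OCC)cc(O[Si](C(C)C)(C(C)C)C(C)C)c1[C@H](C)c1ccc(OCc2ccccc2)cc1
A3 | alternative 3 | 3-(benzyloxy)-8-[(1R)-1-[4-(benzyloxy)phenyl]ethyl]-5,7-dihydroxy-2-(4-methoxyphenyl)-4H-chromen-4-one | COc1ccc(-c2oc3c([C@H](C)c4ccc(OCc5ccccc5)cc4)c(O)cc(O)c3c(=O)c2OCc2ccccc2)cc1
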